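(The data were computed with made-up constants; scatter was added.)

- Start from the delta run: it differs from your flask in one setting, 0.030 M of free monomer against 0.020 M, with the same initiator charge, dosing time and feed volume.

- delta: free monomer 0.030 M (fed, over 3.0 min); initiator 20 µM; run made earlier; the fed solution adds 0.25 times the starting volume
- flask: free monomer 0.020 M (fed, over 3.0 min); initiator 20 µM; time 6.0 min; the fed solution adds 0.25 times the starting volume

- delta (time / s: monomer in chains / %, free monomer / %): 10.0: 0, 4.3; 15.0: 0.1, 8.0; 30.0: 1.5, 15.2; 50.0: 3.3, 23.9; 60.0: 6.8, 27.8; 80.0: 8.6, 34.9; 120: 18.8, 48.2

(each reading ± 0.5 percentage points)

- every charge counts on the volume at the start, and the solution that is fed holds the whole dose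
- the average divides the monomer in chains by the number of chains, living and dead together; two radicals that join make one chain
- the earlier runs do not show the number of chains; that part of a forecast is a guess
- percentages count the whole charge, also what has not yet gone in

- average number of monomer units in a chain (living and dead chains, two that joined counted as one) at 6.0 min
- part of the free monomer that has reacted at 6.0 min

- Carry one number: monomer per initiator, the whole charge of free monomer over the charge of initiator, which is 1000 in your flask and 1500 in delta.
- My reckoning assumes that free monomer reacts in proportion to itself, with a radical supply that does not depend on it. Your flask's percentages then follow delta's, whose readings stop at 18.8% in chains at 120 s, so I leave the conversion beyond that open.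
- For the chains I treat radicals as few at any moment, the quasi-steady state, and I assume that each initiator spent gives two radicals. Two that join make one chain, so chains match initiator spent, both counted on the starting volume, and the average chain length is monomer per initiator times the reacted part of the free monomer, divided by the share of initiator spent.
- On these assumptions your flask and delta stand at equal percentages with equal numbers of chains at equal times, and your flask's chains are shorter than delta's, by the factor 0.667.
- The forecast gives an average chain of 800 and a reacted part of 73%, the latter resting on its reading that “The radical count therefore looks nearly constant”.
- Your flask gives 660 and 60.1%.

    free monomer + initiating radical → growing radical + monomer in chains (k = 1.30 × 10⁵ /M/s)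
    initiator → 2 initiating radical (k = 0.400 /min)
    2 growing radical → dead chain (k = 2.00 × 10⁶ /M/s)
    free monomer + growing radical → monomer in chains + growing radical, rate k4*[growing radical]*[free monomer] (k = 30000 /M/s)

- - At 6.00 min your flask holds 7.00 × 10⁻⁸ M of growing radical, far less than its 1.45 × 10⁻⁵ M of dead chain, and 90.9% of its initiator is spent, so monomer per initiator gives 661 for the average chain. The neighbour flask charges 1.2 × 10⁻⁵ M of initiator, which raises monomer per initiator to 1670. It reaches 51.3% with 9.1% of its initiator left, and the same division gives 940. Its chains average 937 units.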